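**Retrosynthetic overview**
1. Last operations: C1–C10 epoxide (peracid on the macrocyclic E-alkene), C13 acetate (lipase), butenolide by oxidative lactonisation of C6–OH with the cis CH2OH on C11. C11 carries two identical CH2O groups until then, so the tetrasubstituted C7=C11 alkene never has an E/Z problem.
2. C8–O from the macrocyclic C8 ketone (ketoreductase); ten-membered ring by intramolecular Ni/Cr coupling (C6–C7) of an α-bromo enone with a 4,5-epoxy aldehyde.
3. 4,5-Epoxide from catalytic Sharpless epoxidation of the geraniol-derived allylic alcohol (first stereocentres).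
4. C8–C9 by C-acylation of a C9 allylic sulfone (geraniol, SeO2 oxidation) with a bromo enoate made from 1,3-bis(silyloxy)acetone (HWE, bromination), then desulfonylation.
5. Ring order: C4–C5 oxirane → ten-membered carbocycle → butenolide → C1–C10 oxirane.

Assumption: the C8 acyl group is (E)-2-methylbut-2-enoyl (tigloyl); germacrane numbering of the target (C1–C10 ring, C11–C13 lactone carbons, C14 on C10, C15 on C4) is used for all intermediates; TBS = tert-butyldimethylsilyl, TES = triethylsilyl, PMB = 4-methoxybenzyl.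

**Route**

Step 1
Reactants: 1 geraniol
Product: 2 (E)-geranyl 4-methoxybenzyl ether
Conditions: NaH, PMBCl, Bu4NI (cat.), THF–DMF, 0 °C → rt
Reagents that add atoms: 4-methoxybenzyl chloride, COc1ccc(CCl)cc1
Why: Williamson etherification masks the future C6 hydroxyl as a PMB ether that survives the carbanion and SmI2 steps and is later removed oxidatively under neutral conditions.

Step 2
Reactants: 2 (E)-geranyl 4-methoxybenzyl ether
Product: 3 (2E,6E)-8-[(4-methoxybenzyl)oxy]-2,6-dimethylocta-2,6-dien-1-ol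
Conditions: SeO2 (0.3 equiv), t-BuOOH, salicylic acid (cat.), CH2Cl2, 0 °C → rt
Reagents that add atoms: selenium dioxide (catalytic oxygen carrier), O=[Se]=O; tert-butyl hydroperoxide, CC(C)(C)OO
Why: SeO2-catalysed allylic oxidation (ene reaction, then [2,3]-shift) attacks the E-methyl group of the electron-rich terminal alkene and gives the E-allylic alcohol that becomes C9.

Step 3
Reactants: 3 (2E,6E)-8-[(4-methoxybenzyl)oxy]-2,6-dimethylocta-2,6-dien-1-ol
Product: 4 (2E,6E)-1-bromo-8-[(4-methoxybenzyl)oxy]-2,6-dimethylocta-2,6-diene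
Conditions: CBr4, PPh3, CH2Cl2, 0 °C
Reagents that add atoms: carbon tetrabromide, BrC(Br)(Br)Br
Why: The Appel reaction turns the primary allylic alcohol into the bromide by SN2 displacement without allylic transposition or loss of E geometry.

Step 4
Reactants: 4 (2E,6E)-1-bromo-8-[(4-methoxybenzyl)oxy]-2,6-dimethylocta-2,6-diene
Product: 5 (2E,6E)-8-[(4-methoxybenzyl)oxy]-2,6-dimethylocta-2,6-dien-1-yl phenyl sulfone
Conditions: PhSO2Na, DMF, rt
Reagents that add atoms: sodium benzenesulfinate, [Na+].[O-]S(=O)c1ccccc1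
Why: SN2 S-alkylation of the sulfinate gives an allylic sulfone whose carbanion reacts at its α-carbon, making C9 a clean carbon nucleophile.

Step 5
Reactants: 6 1,3-bis(tert-butyldimethylsilyloxy)propan-2-one, 7 trimethyl phosphonoacetate
Product: 8 methyl 4-(TBS-oxy)-3-[(TBS-oxy)methyl]but-2-enoate
Conditions: NaH, THF, 0 °C → rt
Reagents that add atoms: none
Why: Horner–Wadsworth–Emmons olefination of the reactive symmetric ketone gives the C8–C7=C11(C12,C13) unit with two identical CH2OTBS groups on C11.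

Step 6
Reactants: 8 methyl 4-(TBS-oxy)-3-[(TBS-oxy)methyl]but-2-enoate
Product: 10 methyl 2-bromo-4-(TBS-oxy)-3-[(TBS-oxy)methyl]but-2-enoate, via dibromide 9 (not isolated)
Conditions: Br2, CH2Cl2, 0 °C → rt; then Et3N, 0 °C → rt
Reagents that add atoms: bromine, BrBr
Why: Bromine addition followed by base-induced dehydrobromination (addition–elimination) places the vinylic bromide on the α-carbon, the future C7.

Step 7
Reactants: 5 (2E,6E)-8-[(4-methoxybenzyl)oxy]-2,6-dimethylocta-2,6-dien-1-yl phenyl sulfone, 10 methyl 2-bromo-4-(TBS-oxy)-3-[(TBS-oxy)methyl]but-2-enoate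
Product: 11 (6E,10E)-3-bromo-1-(TBS-oxy)-2-[(TBS-oxy)methyl]-12-[(4-methoxybenzyl)oxy]-6,10-dimethyl-5-(phenylsulfonyl)dodeca-2,6,10-trien-4-one
Conditions: 5 (2.1 equiv), n-BuLi (2.0 equiv), THF, −78 °C; then 10, −78 → −40 °C; aq. NH4Cl
Reagents that add atoms: none
Why: Claisen-type C-acylation of the lithiated sulfone at its α-carbon by the ester forms the C8–C9 bond, and the β-keto sulfone is held as its enolate so it cannot react further.

Step 8
Reactants: 11 the β-keto sulfone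
Product: 12 (6E,10E)-3-bromo-1-(TBS-oxy)-2-[(TBS-oxy)methyl]-12-[(4-methoxybenzyl)oxy]-6,10-dimethyldodeca-2,6,10-trien-4-one
Conditions: SmI2 (2.3 equiv), THF–MeOH, −78 °C, 10 min
Reagents that add atoms: none
Why: Single-electron reductive desulfonylation of the α-sulfonyl ketone is far faster than reduction of the vinylic C–Br bond, and kinetic α-protonation of the samarium dienolate keeps the 1(10) alkene in place.

Step 9
Reactants: 12 the PMB-protected bromo enone
Product: 13 (6E,10E)-3-bromo-1-(TBS-oxy)-2-[(TBS-oxy)methyl]-12-hydroxy-6,10-dimethyldodeca-2,6,10-trien-4-one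
Conditions: DDQ, CH2Cl2–pH 7 buffer, 0 °C
Reagents that add atoms: none
Why: Oxidative PMB-ether cleavage frees the C6 allylic alcohol without touching the silyl ethers, the alkenes or the bromo enone.

Step 10
Reactants: 13 the allylic alcohol
Product: 14 (6E,10R,11R)-3-bromo-1-(TBS-oxy)-2-[(TBS-oxy)methyl]-10,11-epoxy-12-hydroxy-6,10-dimethyldodeca-2,6-dien-4-one
Conditions: Ti(OiPr)4 (10 mol%), D-(−)-diethyl tartrate (12 mol%), t-BuOOH, 4 Å MS, CH2Cl2, −20 °C
Reagents that add atoms: tert-butyl hydroperoxide, CC(C)(C)OO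
Why: Catalytic Sharpless asymmetric epoxidation reacts only at the allylic-alcohol alkene, and D-(−)-tartrate gives the (2R,3R)-type epoxy alcohol (C4 R, C5 R), the first stereocentres.

Step 11
Reactants: 14 the epoxy alcohol
Product: 15 C12 aldehyde of 14 (epoxide unchanged in space; CIP 10R,11S in the numbering of 14)
Conditions: Dess–Martin periodinane, CH2Cl2, 0 °C → rt; used at once
Reagents that add atoms: none
Why: Dess–Martin oxidation gives the sensitive α,β-epoxy aldehyde under near-neutral conditions without epimerisation or epoxide opening.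

Step 12
Reactants: 15 the epoxy aldehyde
Product: 16 (1(10)E,4R,5R,6S)-12,13-bis(TBS-oxy)-4,5-epoxy-6-hydroxygermacra-1(10),7(11)-dien-8-one
Conditions: CrCl2 (8 equiv), NiCl2 (5 mol%), DMSO–THF, slow addition to 2 mM, rt; H2O work-up
Reagents that add atoms: none
Why: In this intramolecular Nozaki–Hiyama–Kishi coupling Ni inserts into the activated C–Br bond and the chromium(III) species adds to the aldehyde but not the ketone, closing the ten-membered ring; the 6S (5,6-threo) centre is expected from ring control in the cyclic transition state, as in related Cr- and Pd-mediated germacrane closures onto this kind of epoxy aldehyde.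

Step 13
Reactants: 16 the macrocyclic hydroxy ketone
Product: 17 (1(10)E,4R,5R,6S)-12,13-bis(TBS-oxy)-4,5-epoxy-6-(TES-oxy)germacra-1(10),7(11)-dien-8-one
Conditions: TESCl, imidazole, DMAP (cat.), CH2Cl2, 0 °C → rt
Reagents that add atoms: chlorotriethylsilane, CC[Si](Cl)(CC)CC
Why: Silylation blocks the C6 hydroxyl so that only the C8 hydroxyl formed next can be acylated.

Step 14
Reactants: 17 the silylated macrocyclic ketone
Product: 18 (1(10)E,4R,5R,6S,8S)-12,13-bis(TBS-oxy)-4,5-epoxy-6-(TES-oxy)germacra-1(10),7(11)-dien-8-ol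
Conditions: ketoreductase (NADPH-dependent, panel hit for 8S), NADP+ (cat.), i-PrOH, pH 7 phosphate buffer–MTBE, 30 °C
Reagents that add atoms: none
Why: Enzymatic carbonyl reduction by the ketoreductase, with isopropanol recycling the cofactor, delivers hydride to one face of the ketone (large tetrasubstituted alkenyl side versus small CH2 side) and sets 8S under catalyst control.

Step 15
Reactants: 18 the 8S alcohol, 19 tiglic acid
Product: 21 (1(10)E,4R,5R,6S,8S)-12,13-bis(TBS-oxy)-4,5-epoxy-6-(TES-oxy)germacra-1(10),7(11)-dien-8-yl tiglate, via mixed anhydride 20 (not isolated)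
Conditions: 19, 2,4,6-trichlorobenzoyl chloride, Et3N, toluene, rt; then 18, DMAP, rt
Reagents that add atoms: none
Why: Yamaguchi esterification acylates the hindered allylic alcohol with retention at C8, and the E-configured tiglate is the thermodynamically stable isomer so it does not isomerise.

Step 16
Reactants: 21 the silylated tiglate
Product: 22 (1(10)E,4R,5R,6S,8S)-4,5-epoxy-6,12,13-trihydroxygermacra-1(10),7(11)-dien-8-yl tiglate
Conditions: TBAF–AcOH (1:1), THF, 0 °C → rt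
Reagents that add atoms: none
Why: Buffered fluoride desilylation removes the TES and both TBS groups without acyl migration or epoxide opening.

Step 17
Reactants: 22 the triol
Product: 24 (1(10)E,4R,5R,6S,8S)-4,5-epoxy-13-oxo-8-tigloyloxygermacra-1(10),7(11)-dien-12,6-olide, via lactol aldehyde 23 (not isolated)
Conditions: TEMPO (20 mol%), PhI(OAc)2 (3.3 equiv), CH2Cl2, rt
Reagents that add atoms: none
Why: In this oxoammonium (TEMPO) oxidation the primary CH2OH cis to the C6 hydroxyl closes to the lactol and is oxidised on to the butenolide (oxidative lactonisation), while the other CH2OH stops at the aldehyde.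

Step 18
Reactants: 24 the butenolide aldehyde
Product: 25 (1(10)E,4R,5R,6S,8S)-4,5-epoxy-13-hydroxy-8-tigloyloxygermacra-1(10),7(11)-dien-12,6-olide
Conditions: NaBH4, CeCl3·7H2O, MeOH–THF, −78 °C
Reagents that add atoms: none
Why: Luche reduction gives selective 1,2-reduction of the aldehyde and leaves the lactone, the ester, the epoxide and the hindered conjugated alkene alone.

Step 19
Reactants: 25 the C13 alcohol
Product: 26 (1(10)E,4R,5R,6S,8S)-13-acetoxy-4,5-epoxy-8-tigloyloxygermacra-1(10),7(11)-dien-12,6-olide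
Conditions: lipase (immobilised Candida antarctica lipase B), vinyl acetate, MTBE, 30 °C
Reagents that add atoms: vinyl acetate, C=COC(C)=O
Why: Lipase-catalysed irreversible transesterification acetylates the primary alcohol at neutral pH, avoiding amine bases that could deprotonate the butenolide γ-position next to the epoxide.

Step 20
Reactants: 26 the monoepoxide acetate
Product: 27 (1R,4R,5R,6S,8S,10R)-13-acetoxy-1,10:4,5-diepoxy-8-tigloyloxygermacr-7(11)-en-12,6-olide (CNP0251711.1)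
Conditions: mCPBA (1.1 equiv), CH2Cl2, −10 → 0 °C
Reagents that add atoms: meta-chloroperoxybenzoic acid, OOC(=O)c1cccc(Cl)c1
Why: Prilezhaev epoxidation reacts only at the one electron-rich alkene, and the peracid attacks the outer face of the E-1(10) alkene in the ring conformer with C14 and C15 on the same side, giving the trans (1R,10R) epoxide as in related 4,5-epoxy germacranolides.

**Compound list**

1 | geraniol, (2E)-3,7-dimethylocta-2,6-dien-1-ol | OC/C=C(\C)CCC=C(C)C | starting material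
2 | (E)-geranyl 4-methoxybenzyl ether | COc1ccc(COC/C=C(\C)CCC=C(C)C)cc1 | intermediate
3 | (2E,6E)-8-[(4-methoxybenzyl)oxy]-2,6-dimethylocta-2,6-dien-1-ol | COc1ccc(COC/C=C(\C)CC/C=C(\C)CO)cc1 | intermediate
4 | (2E,6E)-1-bromo-8-[(4-methoxybenzyl)oxy]-2,6-dimethylocta-2,6-diene | COc1ccc(COC/C=C(\C)CC/C=C(\C)CBr)cc1 | intermediate
5 | (2E,6E)-8-[(4-methoxybenzyl)oxy]-2,6-dimethylocta-2,6-dien-1-yl phenyl sulfone | COc1ccc(COC/C=C(\C)CC/C=C(\C)CS(=O)(=O)c2ccccc2)cc1 | intermediate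
6 | 1,3-bis(tert-butyldimethylsilyloxy)propan-2-one | CC(C)(C)[Si](C)(C)OCC(=O)CO[Si](C)(C)C(C)(C)C | starting material
7 | trimethyl phosphonoacetate | COC(=O)CP(=O)(OC)OC | starting material
8 | methyl 4-(TBS-oxy)-3-[(TBS-oxy)methyl]but-2-enoate | COC(=O)C=C(CO[Si](C)(C)C(C)(C)C)CO[Si](C)(C)C(C)(C)C | intermediate
9 | methyl 2,3-dibromo-4-(TBS-oxy)-3-[(TBS-oxy)methyl]butanoate (racemic) | COC(=O)C(Br)C(Br)(CO[Si](C)(C)C(C)(C)C)CO[Si](C)(C)C(C)(C)C | intermediate
10 | methyl 2-bromo-4-(TBS-oxy)-3-[(TBS-oxy)methyl]but-2-enoate | COC(=O)C(Br)=C(CO[Si](C)(C)C(C)(C)C)CO[Si](C)(C)C(C)(C)C | intermediate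
11 | (6E,10E)-3-bromo-1-(TBS-oxy)-2-[(TBS-oxy)methyl]-12-[(4-methoxybenzyl)oxy]-6,10-dimethyl-5-(phenylsulfonyl)dodeca-2,6,10-trien-4-one (racemic at C5 = C9 of the target) | COc1ccc(COC/C=C(\C)CC/C=C(\C)C(C(=O)C(Br)=C(CO[Si](C)(C)C(C)(C)C)CO[Si](C)(C)C(C)(C)C)S(=O)(=O)c2ccccc2)cc1 | intermediate
12 | (6E,10E)-3-bromo-1-(TBS-oxy)-2-[(TBS-oxy)methyl]-12-[(4-methoxybenzyl)oxy]-6,10-dimethyldodeca-2,6,10-trien-4-one | COc1ccc(COC/C=C(\C)CC/C=C(\C)CC(=O)C(Br)=C(CO[Si](C)(C)C(C)(C)C)CO[Si](C)(C)C(C)(C)C)cc1 | intermediate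
13 | (6E,10E)-3-bromo-1-(TBS-oxy)-2-[(TBS-oxy)methyl]-12-hydroxy-6,10-dimethyldodeca-2,6,10-trien-4-one | OC/C=C(\C)CC/C=C(\C)CC(=O)C(Br)=C(CO[Si](C)(C)C(C)(C)C)CO[Si](C)(C)C(C)(C)C | intermediate
14 | (6E,10R,11R)-3-bromo-1-(TBS-oxy)-2-[(TBS-oxy)methyl]-10,11-epoxy-12-hydroxy-6,10-dimethyldodeca-2,6-dien-4-one (C4 R, C5 R of the target) | CC(C)(C)[Si](C)(C)OCC(CO[Si](C)(C)C(C)(C)C)=C(Br)C(=O)C/C(C)=C/CC[C@@]1(C)O[C@@H]1CO | intermediate
15 | C12 aldehyde of 14 (epoxy aldehyde; same spatial arrangement, CIP 10R,11S in the numbering of 14) | CC(C)(C)[Si](C)(C)OCC(CO[Si](C)(C)C(C)(C)C)=C(Br)C(=O)C/C(C)=C/CC[C@@]1(C)O[C@@H]1C=O | intermediate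
16 | (1(10)E,4R,5R,6S)-12,13-bis(TBS-oxy)-4,5-epoxy-6-hydroxygermacra-1(10),7(11)-dien-8-one | O=C1C/C(C)=C/CC[C@@]2(C)O[C@@H]2[C@@H](O)C1=C(CO[Si](C)(C)C(C)(C)C)CO[Si](C)(C)C(C)(C)C | intermediate
17 | (1(10)E,4R,5R,6S)-12,13-bis(TBS-oxy)-4,5-epoxy-6-(TES-oxy)germacra-1(10),7(11)-dien-8-one | O=C1C/C(C)=C/CC[C@@]2(C)O[C@@H]2[C@@H](O[Si](CC)(CC)CC)C1=C(CO[Si](C)(C)C(C)(C)C)CO[Si](C)(C)C(C)(C)C | intermediate
18 | (1(10)E,4R,5R,6S,8S)-12,13-bis(TBS-oxy)-4,5-epoxy-6-(TES-oxy)germacra-1(10),7(11)-dien-8-ol | O[C@H]1C/C(C)=C/CC[C@@]2(C)O[C@@H]2[C@@H](O[Si](CC)(CC)CC)C1=C(CO[Si](C)(C)C(C)(C)C)CO[Si](C)(C)C(C)(C)C | intermediate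
19 | tiglic acid, (E)-2-methylbut-2-enoic acid | C/C=C(\C)C(=O)O | starting material
20 | tiglic 2,4,6-trichlorobenzoic anhydride | C/C=C(\C)C(=O)OC(=O)c1c(Cl)cc(Cl)cc1Cl | intermediate
21 | (1(10)E,4R,5R,6S,8S)-12,13-bis(TBS-oxy)-4,5-epoxy-6-(TES-oxy)germacra-1(10),7(11)-dien-8-yl tiglate | C/C=C(\C)C(=O)O[C@H]1C/C(C)=C/CC[C@@]2(C)O[C@@H]2[C@@H](O[Si](CC)(CC)CC)C1=C(CO[Si](C)(C)C(C)(C)C)CO[Si](C)(C)C(C)(C)C | intermediate
22 | (1(10)E,4R,5R,6S,8S)-4,5-epoxy-6,12,13-trihydroxygermacra-1(10),7(11)-dien-8-yl tiglate | C/C=C(\C)C(=O)O[C@H]1C/C(C)=C/CC[C@@]2(C)O[C@@H]2[C@@H](O)C1=C(CO)CO | intermediate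
23 | 12,6-lactol (cyclic hemiacetal, C12 epimers) of the 12,13-dialdehyde, 8-tiglate | C/C=C(\C)C(=O)O[C@H]1C/C(C)=C/CC[C@@]2(C)O[C@@H]2[C@H]2OC(O)C(C=O)=C12 | intermediate
24 | (1(10)E,4R,5R,6S,8S)-4,5-epoxy-13-oxo-8-tigloyloxygermacra-1(10),7(11)-dien-12,6-olide | C/C=C(\C)C(=O)O[C@H]1C/C(C)=C/CC[C@@]2(C)O[C@@H]2[C@H]2OC(=O)C(C=O)=C12 | intermediate
25 | (1(10)E,4R,5R,6S,8S)-4,5-epoxy-13-hydroxy-8-tigloyloxygermacra-1(10),7(11)-dien-12,6-olide | C/C=C(\C)C(=O)O[C@H]1C/C(C)=C/CC[C@@]2(C)O[C@@H]2[C@H]2OC(=O)C(CO)=C12 | intermediate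
26 | (1(10)E,4R,5R,6S,8S)-13-acetoxy-4,5-epoxy-8-tigloyloxygermacra-1(10),7(11)-dien-12,6-olide | C/C=C(\C)C(=O)O[C@H]1C/C(C)=C/CC[C@@]2(C)O[C@@H]2[C@H]2OC(=O)C(COC(C)=O)=C12 | intermediate
27 | (1R,4R,5R,6S,8S,10R)-13-acetoxy-1,10:4,5-diepoxy-8-tigloyloxygermacr-7(11)-en-12,6-olide (CNP0251711.1) | C/C=C(\C)C(=O)O[C@H]1C[C@@]2(C)O[C@@H]2CC[C@@]2(C)O[C@@H]2[C@H]2OC(=O)C(COC(C)=O)=C12 | target

**Totals and risks**

Total step count: 20. Longest linear sequence: 18 steps (steps 1–4 and 7–20, from geraniol); the two-step branch 5–6 joins at step 7.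

The three steps most likely to fail:

Step 12, the Ni/Cr ring closure. The ten-membered ring may close in low yield, and the new C6 centre may follow open-chain Felkin control instead of ring control. In the second case the coupling of 15 gives the C6 epimer, (1(10)E,4R,5R,6R)-12,13-bis(TBS-oxy)-4,5-epoxy-6-hydroxygermacra-1(10),7(11)-dien-8-one F4. The fallback replaces ring-controlled addition by a stereoinversion: Mitsunobu reaction of F4 with 4-nitrobenzoic acid (PPh3, DIAD, toluene, 0 °C) gives the inverted (6S)-4-nitrobenzoate F5, and mild methanolysis (K2CO3, MeOH, 0 °C) returns to the route at 16.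

Step 14, the ketoreductase reduction. The trisilylated macrocyclic ketone 17 is large and lipophilic and may not be accepted by any enzyme of the panel. The fallback gives up catalyst control: 17 is reduced with NaBH4/CeCl3 (MeOH, −78 °C) under substrate control. Any 8S alcohol formed is 18 itself. If the product is the 8R alcohol, (1(10)E,4R,5R,6S,8R)-12,13-bis(TBS-oxy)-4,5-epoxy-6-(TES-oxy)germacra-1(10),7(11)-dien-8-ol F6, a Mitsunobu esterification of F6 with tiglic acid 19 (PPh3, DIAD) inverts C8 and installs the ester in one operation, returning to the route at 21.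

Step 7, the C-acylation. The hindered, tetrasubstituted bromo ester 10 may react sluggishly, or the carbanion may attack bromine. The fallback changes acyl substitution into carbonyl addition plus oxidation. Starting from 10, DIBAL-H (CH2Cl2, −78 °C) gives the allylic alcohol 2-bromo-4-(TBS-oxy)-3-[(TBS-oxy)methyl]but-2-en-1-ol F1; MnO2 oxidises it to the enal 2-bromo-4-(TBS-oxy)-3-[(TBS-oxy)methyl]but-2-enal F2; lithiated 5 adds to F2 at −78 °C to give the β-hydroxy sulfone F3 as a diastereomer mixture; Dess–Martin oxidation of F3 returns to the route at 11.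

Further compounds
F1 | step 7 | 2-bromo-4-(TBS-oxy)-3-[(TBS-oxy)methyl]but-2-en-1-ol | OCC(Br)=C(CO[Si](C)(C)C(C)(C)C)CO[Si](C)(C)C(C)(C)C
F2 | step 7 | 2-bromo-4-(TBS-oxy)-3-[(TBS-oxy)methyl]but-2-enal | O=CC(Br)=C(CO[Si](C)(C)C(C)(C)C)CO[Si](C)(C)C(C)(C)C
F3 | step 7 | (6E,10E)-3-bromo-1-(TBS-oxy)-2-[(TBS-oxy)methyl]-12-[(4-methoxybenzyl)oxy]-6,10-dimethyl-5-(phenylsulfonyl)dodeca-2,6,10-trien-4-ol (diastereomer mixture) | COc1ccc(COC/C=C(\C)CC/C=C(\C)C(C(O)C(Br)=C(CO[Si](C)(C)C(C)(C)C)CO[Si](C)(C)C(C)(C)C)S(=O)(=O)c2ccccc2)cc1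
F4 | step 12 | (1(10)E,4R,5R,6R)-12,13-bis(TBS-oxy)-4,5-epoxy-6-hydroxygermacra-1(10),7(11)-dien-8-one | O=C1C/C(C)=C/CC[C@@]2(C)O[C@@H]2[C@H](O)C1=C(CO[Si](C)(C)C(C)(C)C)CO[Si](C)(C)C(C)(C)C
F5 | step 12 | (1(10)E,4R,5R,6S)-12,13-bis(TBS-oxy)-4,5-epoxy-8-oxogermacra-1(10),7(11)-dien-6-yl 4-nitrobenzoate | O=C1C/C(C)=C/CC[C@@]2(C)O[C@@H]2[C@@H](OC(=O)c3ccc(cc3)[N+](=O)[O-])C1=C(CO[Si](C)(C)C(C)(C)C)CO[Si](C)(C)C(C)(C)C
F6 | step 14 | (1(10)E,4R,5R,6S,8R)-12,13-bis(TBS-oxy)-4,5-epoxy-6-(TES-oxy)germacra-1(10),7(11)-dien-8-ol | O[C@@H]1C/C(C)=C/CC[C@@]2(C)O[C@@H]2[C@@H](O[Si](CC)(CC)CC)C1=C(CO[Si](C)(C)C(C)(C)C)CO[Si](C)(C)C(C)(C)C
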